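The charge is the unit at this board: the starting material of a flask counts as one, and the coupling partner is counted in that unit, as equivalents.

| flask | starting material | coupling partner | capture agent | remark | time |
|---|---|---|---|---|---|
| dawn | 11 mM | 11 mM | 0.48 mM | run made earlier |  |
| autumn | 11 mM | 11 mM | 0.69 mM | run made earlier |  |
| dusk | 5.6 mM | 11 mM | 0.55 mM | run made earlier |  |
| Saturday's | 6.0 mM | 20.0 mM | 0.550 mM |  | 1.0 h |
| Friday's | 8.0 mM | 11.0 mM | 0.550 mM |  | 1.0 h |
| Wednesday's | 4.0 mM | 20.0 mM | 0.400 mM |  | 1.0 h |
| Tuesday's | 11 mM | 11.0 mM | 0.550 mM |  | 1.0 h |

| run | time / min | double product / % | starting material / % |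
|---|---|---|---|
| dawn | 8.00 | 2.8 | 27.4 |
| dawn | 15.0 | 3.0 | 16.5 |
| dawn | 25.0 | 3.9 | 11.0 |
| dawn | 30.0 | 4.1 | 9.6 |
| dawn | 40.0 | 4.6 | 8.4 |
| autumn | 4.00 | 0.6 | 41.4 |
| autumn | 10.0 | 2.4 | 23.1 |
| autumn | 20.0 | 3.9 | 13.6 |
| autumn | 30.0 | 4.4 | 10.2 |
| autumn | 40.0 | 4.0 | 8.7 |
| dusk | 4.00 | 1.1 | 33.3 |
| dusk | 10.0 | 4.2 | 10.2 |
| dusk | 20.0 | 8.3 | 1.3 |
| dusk | 30.0 | 13.1 | 0.4 |
| dusk | 40.0 | 17.3 | 0 |

(standard deviation of a reading: 0.5 percentage points)

- a reading or a percentage of double product counts all its forms, free or not

1. ranking by amount of double product, in percent of the starting material charged, from high to low, at 1.0 h (Saturday's / Friday's / Wednesday's / Tuesday's)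
2. the amount of double product, in percent of the starting material charged of the flask you put first, at 1.0 h
3. the amount of double product, in percent of the starting material charged of the flask you put last, at 1.0 h

In the dusk run the starting material reads 1.3% at 20.0 min, less than the 8.3% of double product by then. So we both treat the first coupling as quick: it spends one equivalent of partner and leaves first product at one. Dusk charged 1.96 equivalents, which leaves 0.964 of spare partner against that one, so I count the two as equal and falling together. The reading 17.3% at 40.0 min then gives the coupling constant, the second-order constant of first product with partner: 9.34 × 10⁻⁴ /mM/min, a reading with the scatter of 0.5 percentage points in it.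

My colleague sees dusk climbing straight and takes the initial rate: the fraction turned is this constant times spare partner times time. That gives 89.7% for Wednesday's, 78.4% for Saturday's and 16.8% for Friday's.

I take logarithms. On this count spare partner and first product fall together, so their difference stays fixed, and the ratio of spare partner to first product shifts by a fixed number of decades per hour, set by the constant times that difference: upward in Wednesday's and Saturday's, downward in Friday's. Wednesday's starts at a ratio of 4.00 and gains 0.292 decades, reaching 7.84. The difference is 3.00 charges, so first product stands at that difference over the ratio less one, and double product at 56.1%. The same steps give 49.7% for Saturday's and 12.8% for Friday's. Tuesday's has no spare partner on this count, and dawn and autumn, with its charges of starting material and partner, last read 4.6% and 4.0%.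

The forecast gives Wednesday's > Saturday's > Friday's > Tuesday's, with 55% first and 5.3% last, and says of the flat dawn and autumn runs that “equimolar partner is used up in the first step”. It reached these by its own route. Its top lies near my 56.1%, and my colleague's line stands higher at 89.7%.

The flask gives Wednesday's > Saturday's > Friday's > Tuesday's, with 55.8% for Wednesday's and 5.07% for Tuesday's. The line overshoots Wednesday's by 34 points, and Friday's, which holds 13.7%, by 3.1 points, less, so the ground of the line is a flask with a low percentage of double product, such as Friday's.

    starting material + coupling partner → first product (k = 32.0 /M/min)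
    coupling partner + first product → double product (k = 0.990 /M/min)
    crystals ⇌ double product, rate k3*(cs3 - [double product]) while solid is left; crystals form when [double product] > cs3 (solubility = 0.950 mM, k = 1.90 /min)
    first product + capture agent → trapped intermediate (k = 3.30 /M/min)

The neighbour of Wednesday's holds 50 mM of partner, 12.5 equiv. Its ratio starts at 11.5 and gains 1.02 decades, which gives 91.2% of double product. That flask holds 90.3% of double product, with 85% of its own charge of partner still there, unbound.

The numbers in the tables were generated by integration for substances that don't exist; the scatter is artificial.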